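**Retrosynthetic overview**

- Endgame: the enone carbonyl (allylic C–H oxidation), the two esters (acylations) and the two carbinol centres (conjugate borylation, then 1,3-anti reduction) are put on a tricyclic cycloheptenone; the C(CH3)=CH unit of the six-membered ring comes from a tertiary alcohol.
- Key disconnection (two bonds, one flask): the bond from the angelate-bearing CH to the C(CH3)2 carbon (closes the seven-membered ring) and the bond from the methyl-bearing quaternary cyclobutane carbon to the cyclobutane CH next to the C(CH3)=CH unit (closes the four-membered ring). This leads back to monocyclic epoxy ynone 14.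
- Enabling feature: in the seven-membered ring the acetate-bearing carbon is a ketone whose only enolisable α-carbon is the quaternary cyclobutane carbon and whose β-carbon is the angelate-bearing carbon. An ynone therefore first accepts a tertiary radical born at the C(CH3)2 carbon (from an isopropenyl group) and then supplies the enolate; that α-carbon lies 1,3 across the six-membered ring from the ring CH to be bonded, which is made an epoxide carbon.
- 14 comes from (1S,4R)-p-mentha-2,8-dien-1-ol: Ireland–Claisen rearrangement of its isobutyrate sets the cis ring stereocentres and brings in the C(CH3)2 carbon; hydroboration, decarboxylative olefination, ynone assembly and epoxidation follow.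
- Order of ring formation: six-membered ring (chiral pool), then seven-membered ring, then cyclobutane (the last two in step 9).

Key step: step 9

Assumption: (1S,4R)-p-mentha-2,8-dien-1-ol (hydroxyl and isopropenyl on the same ring face; the limonene-derived alcohol sold for cannabinoid synthesis) is taken as the commercial starting material.

Remark: the side-chain methine carbon created in step 3 is carried as a mixture of epimers (drawn without configuration in 7 to 15, as is the carbinol carbon of 12); it becomes the configurationally defined quaternary cyclobutane carbon in step 9.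

**Route**

Step 1
Reactants: 1 (1S,4R)-p-mentha-2,8-dien-1-ol; 2 isobutyryl chloride
Product: 3 tertiary allylic isobutyrate
Conditions: i-PrCOCl, Et3N, DMAP (cat.), CH2Cl2, 0 °C → rt
Reagents that add atoms: isobutyryl chloride, CC(C)C(=O)Cl
Why: Nucleophile-catalysed O-acylation (DMAP) of the tertiary allylic alcohol under basic, non-ionising conditions gives the allylic isobutyrate with both stereocentres of 1 untouched.

Step 2
Reactants: 3 tertiary allylic isobutyrate
Product: 6 cis-Claisen acid, via silyl ketene acetal 4 (not isolated), via trimethylsilyl ester 5 (not isolated)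
Conditions: LiN(i-Pr)2, THF, −78 °C; Me3SiCl, −78 → 60 °C; then 1 M HCl
Reagents that add atoms: none
Why: Ireland–Claisen rearrangement: the [3,3]-shift of the silyl ketene acetal is suprafacial across the cyclohexenyl unit, so the new quaternary carbon is delivered to the ring carbon next to the isopropenyl-bearing one on the face that carried the ester oxygen (cis to isopropenyl), the configuration of the carbinol carbon of 1 thus being relayed to the new ring stereocentre while the double bond moves to the methyl-bearing carbon.

Step 3
Reactants: 6 cis-Claisen acid
Product: 8 hydroxy acid, via bis-borane adduct 7 (not isolated)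
Conditions: 9-BBN (2.5 equiv), THF, 0 °C → rt; then NaOH, H2O2, 0 °C
Reagents that add atoms: hydrogen peroxide, OO
Why: Hydroboration–oxidation with the bulky 9-BBN is selective for the terminal 1,1-disubstituted alkene over the hindered trisubstituted ring alkene and places the hydroxyl on the terminal carbon, the new side-chain methine forming as an epimer mixture that is of no consequence.

Step 4
Reactants: 8 hydroxy acid
Product: 9 isopropenyl alcohol
Conditions: 9-(2-chlorophenyl)acridine (10 mol%), Co(dmgH)2(py)Cl (5 mol%), 400 nm LED, CH2Cl2, rt
Reagents that add atoms: none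
Why: Decarboxylative olefination under acridine/Co(dmgH)2(py)Cl dual photocatalysis: proton-coupled electron transfer in the acridine–acid complex expels CO2 to give the tertiary radical, from which the cobalt complex removes one of the six accessible methyl hydrogens to form the isopropenyl group without touching the ring stereocentres.

Step 5
Reactants: 9 isopropenyl alcohol
Product: 10 aldehyde
Conditions: Dess–Martin periodinane, NaHCO3, CH2Cl2, 0 °C → rt
Reagents that add atoms: none
Why: Dess–Martin oxidation converts the primary alcohol into the aldehyde under buffered conditions that spare both alkenes.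

Step 6
Reactants: 10 aldehyde; 11 ethynylmagnesium bromide
Product: 12 propargylic alcohol
Conditions: HC≡CMgBr, THF, −78 → 0 °C; aq. NH4Cl
Reagents that add atoms: ethynylmagnesium bromide, C#C[Mg]Br
Why: Grignard 1,2-addition of the alkynyl nucleophile to the aldehyde gives the propargylic alcohol, whose new carbinol centre (epimer mixture) is erased in the next step.

Step 7
Reactants: 12 propargylic alcohol
Product: 13 diene ynone
Conditions: Dess–Martin periodinane, NaHCO3, CH2Cl2, 0 °C
Reagents that add atoms: none
Why: Dess–Martin oxidation of the secondary propargylic alcohol gives the terminal ynone.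

Step 8
Reactants: 13 diene ynone
Product: 14 epoxy ynone
Conditions: m-CPBA (1.05 equiv), NaHCO3, CH2Cl2, −20 °C
Reagents that add atoms: m-chloroperbenzoic acid, O=C(OO)c1cccc(Cl)c1
Why: Prilezhaev epoxidation: the trisubstituted ring alkene is the most electron-rich π-bond (the isopropenyl group reacts more slowly and the ynone not at all) and is attacked on the face opposite to the two cis ring substituents, which sets both epoxide carbons trans to them.

Step 9
Reactants: 14 epoxy ynone
Product: 16 tricyclic hydroxy enone, via bicyclic epoxy enone 15 (not isolated)
Conditions: Fe(acac)3 (0.5 equiv), PhSiH3, EtOH/THF, 0.01 M, 40 °C; then t-BuOK, t-BuOH, 50 °C (same flask)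
Reagents that add atoms: none
Why: Proposed new method: hydrogen-atom transfer from an iron hydride (Fe(acac)3/PhSiH3) to the isopropenyl group gives the tertiary radical at the future gem-dimethyl carbon, which adds in Giese fashion to the terminal carbon of the ynone and, after the vinyl radical has taken up hydrogen, leaves the cis-cycloheptenone 15; t-BuOK then generates the cross-conjugated enolate at the only enolisable carbon (the side-chain methine), and this carbon opens the epoxide at its secondary carbon to close the cyclobutane. The closest known reaction types are the hydrogen-atom-transfer-initiated reductive coupling of alkenes with conjugate acceptors, the epoxynitrile cyclisation to cyclobutanes and the intramolecular enolate alkylation that builds the pinane four-membered ring; running both closures in one flask on an ynone acceptor is what is new. Modes of closure: seven-membered ring by 7-endo-dig radical addition, four-membered ring by 4-exo-tet nucleophilic opening of the epoxide. Stereocentres: the quaternary cyclobutane carbon is dictated by the seven-membered ring already formed (its carbonyl arm is tied to the gem-dimethyl side, so the methyl group ends over the six-membered ring), the attacked epoxide carbon is inverted by backside attack from the face of the two cis substituents, and the tertiary carbinol keeps the epoxide configuration. The step needs attack at the ynone terminus and not at its α-carbon (secured by polarity matching of the nucleophilic tertiary radical and by the unhindered CH terminus), opening at the secondary and not the tertiary epoxide carbon (secured by basic SN2 conditions and the collinear exo trajectory), and C- not O-alkylation (secured by the ring-bound enolate, whose oxygen lies in the ring plane away from the epoxide while the α-carbon π-face sits over it).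

Step 10
Reactants: 16 tricyclic hydroxy enone
Product: 17 tricyclic dienone
Conditions: Burgess reagent, PhMe, 60 °C
Reagents that add atoms: none
Why: Burgess dehydration (syn-elimination of the sulfamate ester) of the tertiary alcohol under neutral conditions should give the endocyclic trisubstituted alkene, elimination toward the bridgehead being forbidden by Bredt's rule.

Step 11
Reactants: 17 tricyclic dienone
Product: 19 hydroxy ketone, via boryl ketone 18 (not isolated)
Conditions: CuCl (5 mol%), NaOt-Bu, DTBM-SEGPHOS (enantiomer matched to the required face), B2pin2, MeOH, THF, rt; then H2O2, pH 7 buffer, 0 °C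
Reagents that add atoms: hydrogen peroxide, OO
Why: Copper-catalysed enantioselective conjugate borylation followed by stereoretentive oxidation of the carbon–boron bond: the chiral bisphosphine boryl copper complex formed from CuCl, not the nearly unbiased substrate, chooses the enone face and so sets the carbinol centre next to the gem-dimethyl carbon.

Step 12
Reactants: 19 hydroxy ketone
Product: 20 anti-diol
Conditions: Me4NBH(OAc)3, MeCN/AcOH, −30 °C
Reagents that add atoms: none
Why: Evans–Saksena directed reduction: the free hydroxyl exchanges onto boron and delivers hydride intramolecularly to the ketone, which gives the 1,3-anti diol and thereby sets the second carbinol centre.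

Step 13
Reactants: 20 anti-diol; 21 acetic anhydride
Product: 22 monoacetate
Conditions: Ac2O (1.05 equiv), pyridine, CH2Cl2, −20 °C
Reagents that add atoms: acetic anhydride, CC(=O)OC(C)=O
Why: Site-selective acetylation: the carbinol beside the tied-back cyclobutane carbon is less hindered than the one flanked by the gem-dimethyl group, so one equivalent of acetic anhydride at low temperature should esterify it first.

Step 14
Reactants: 22 monoacetate; 23 angelic acid
Product: 24 acetate angelate
Conditions: angelic acid, 2,4,6-Cl3C6H2COCl, Et3N, PhMe, rt; then 22, 75 °C
Reagents that add atoms: angelic acid, C/C=C(/C)C(=O)O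
Why: Yamaguchi-type esterification through the mixed 2,4,6-trichlorobenzoic anhydride of angelic acid, run without a nucleophilic catalyst so that the Z-configured angelate is transferred to the hindered carbinol without isomerisation to the tiglate.

Step 15
Reactants: 24 acetate angelate
Product: 25 target CNP0260482.1
Conditions: Rh2(cap)4 (1 mol%), t-BuOOH (70% aq.), K2CO3, CH2Cl2, rt
Reagents that add atoms: tert-butyl hydroperoxide, CC(C)(C)OO
Why: Allylic C–H oxidation with Rh2(cap)4 and tert-butyl hydroperoxide at the only allylic methylene of the electron-rich ring alkene, the reaction type that converts α-pinene into verbenone, gives the enone while the electron-poor angelate alkene and the bridgehead allylic position are left alone.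

**Compound list**

1 | (1S,4R)-p-mentha-2,8-dien-1-ol, hydroxyl cis to isopropenyl | C=C(C)[C@@H]1CC[C@](C)(O)C=C1 | starting material
2 | isobutyryl chloride | CC(C)C(=O)Cl | starting material
3 | tertiary allylic isobutyrate: (1S,4R)-1-methyl-4-(prop-1-en-2-yl)cyclohex-2-en-1-yl 2-methylpropanoate | C=C(C)[C@@H]1CC[C@](C)(OC(=O)C(C)C)C=C1 | intermediate
4 | silyl ketene acetal (O-trimethylsilyl ketene acetal of 3) | C=C(C)[C@@H]1CC[C@](C)(OC(O[Si](C)(C)C)=C(C)C)C=C1 | intermediate (not isolated)
5 | trimethylsilyl ester of 6 | C=C(C)[C@@H]1CCC(C)=C[C@@H]1C(C)(C)C(=O)O[Si](C)(C)C | intermediate (not isolated)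
6 | cis-Claisen acid: 2-methyl-2-[3-methyl-6-(prop-1-en-2-yl)cyclohex-2-en-1-yl]propanoic acid, ring substituents cis | C=C(C)[C@@H]1CCC(C)=C[C@@H]1C(C)(C)C(=O)O | intermediate
7 | bis-borane adduct of 6 (9-BBN on the terminal side-chain carbon and as acyloxyborane) | CC(CB1C2CCCC1CCC2)[C@@H]1CCC(C)=C[C@@H]1C(C)(C)C(=O)OB1C2CCCC1CCC2 | intermediate (not isolated)
8 | hydroxy acid: 2-[6-(1-hydroxypropan-2-yl)-3-methylcyclohex-2-en-1-yl]-2-methylpropanoic acid, ring substituents cis | CC(CO)[C@@H]1CCC(C)=C[C@@H]1C(C)(C)C(=O)O | intermediate
9 | isopropenyl alcohol: 2-[4-methyl-2-(prop-1-en-2-yl)cyclohex-3-en-1-yl]propan-1-ol, ring substituents cis | CC(CO)[C@@H]1CCC(C)=C[C@@H]1C(C)=C | intermediate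
10 | aldehyde: 2-[4-methyl-2-(prop-1-en-2-yl)cyclohex-3-en-1-yl]propanal, ring substituents cis | CC(C=O)[C@@H]1CCC(C)=C[C@@H]1C(C)=C | intermediate
11 | ethynylmagnesium bromide | C#C[Mg]Br | starting material
12 | propargylic alcohol: 4-[4-methyl-2-(prop-1-en-2-yl)cyclohex-3-en-1-yl]pent-1-yn-3-ol, ring substituents cis | CC(C(O)C#C)[C@@H]1CCC(C)=C[C@@H]1C(C)=C | intermediate
13 | diene ynone: 4-[4-methyl-2-(prop-1-en-2-yl)cyclohex-3-en-1-yl]pent-1-yn-3-one, ring substituents cis | CC(C(=O)C#C)[C@@H]1CCC(C)=C[C@@H]1C(C)=C | intermediate
14 | epoxy ynone: 4-[6-methyl-2-(prop-1-en-2-yl)-7-oxabicyclo[4.1.0]heptan-3-yl]pent-1-yn-3-one, epoxide trans to the two cis ring substituents | CC(C(=O)C#C)[C@@H]1CC[C@@]2(C)O[C@H]2[C@@H]1C(C)=C | intermediate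
15 | bicyclic epoxy enone: cis-fused 4,4,7-trimethylcyclohept-2-enone / methylcyclohexane epoxide | C1=CC(=O)C(C)[C@@H]2CC[C@@]3(C)O[C@H]3[C@@H]2C1(C)C | intermediate (not isolated)
16 | tricyclic hydroxy enone: cyclobutane closed, tertiary alcohol on the six-membered ring | C1=CC(=O)[C@@]2(C)[C@@H]3CC[C@@](C)(O)[C@H]2[C@@H]3C1(C)C | intermediate
17 | tricyclic dienone: cycloheptenone plus C(CH3)=CH in the six-membered ring | C1=CC(=O)[C@@]2(C)[C@@H]3CC=C(C)[C@H]2[C@@H]3C1(C)C | intermediate
18 | boryl ketone: pinacolboryl group on the carbon next to the gem-dimethyl carbon | CC1(C)OB(OC1(C)C)[C@@H]1CC(=O)[C@@]2(C)[C@@H]3CC=C(C)[C@H]2[C@@H]3C1(C)C | intermediate (not isolated)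
19 | hydroxy ketone: β-hydroxy ketone, hydroxyl next to the gem-dimethyl carbon | O[C@@H]1CC(=O)[C@@]2(C)[C@@H]3CC=C(C)[C@H]2[C@@H]3C1(C)C | intermediate
20 | anti-diol: 1,3-anti diol of the seven-membered ring | O[C@@H]1C[C@@H](O)[C@@]2(C)[C@@H]3CC=C(C)[C@H]2[C@@H]3C1(C)C | intermediate
21 | acetic anhydride | CC(=O)OC(C)=O | starting material
22 | monoacetate: acetate on the carbinol next to the quaternary cyclobutane carbon, free hydroxyl next to the gem-dimethyl carbon | O[C@@H]1C[C@@H](OC(C)=O)[C@@]2(C)[C@@H]3CC=C(C)[C@H]2[C@@H]3C1(C)C | intermediate
23 | angelic acid, (Z)-2-methylbut-2-enoic acid | C/C=C(/C)C(=O)O | starting material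
24 | acetate angelate: target lacking the enone carbonyl (CH2 in its place) | C/C=C(/C)C(=O)O[C@@H]1C[C@@H](OC(C)=O)[C@@]2(C)[C@@H]3CC=C(C)[C@H]2[C@@H]3C1(C)C | intermediate
25 | CNP0260482.1 | C/C=C(/C)C(=O)O[C@@H]1C[C@@H](OC(C)=O)[C@@]2(C)[C@@H]3C(=O)C=C(C)[C@H]2[C@@H]3C1(C)C | target

**Step count and risks**

Total step count: 15. Longest linear sequence: 15 steps (1 to 25; the route is linear).

Steps most likely to fail:

Step 9 (carries the label). The tertiary radical may be reduced to an isopropyl group before it reaches the ynone, or the enolate may fail to open the hindered epoxide (base-induced epoxide isomerisation, or ring opening at the wrong carbon). Fallback with known chemistry, setting out from 8: Dess–Martin oxidation gives aldehyde acid F1, addition of HC≡CMgBr gives propargylic alcohol acid F2, and a second Dess–Martin oxidation gives ynone acid F3. Visible-light photoredox decarboxylative Giese cyclisation of the tertiary carboxylate (Ir[dF(CF3)ppy]2(dtbbpy)PF6, K2HPO4, DMF, blue LED) then closes the seven-membered ring without any hydride reagent and gives bicyclic dienone F4. Epoxidation of its trisubstituted ring alkene with m-CPBA gives 15, now isolated, and the four-membered ring is closed in a separate step with KN(SiMe3)2 in toluene, which returns to the route at 16.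

Step 13. Site selectivity may be poor, with acetylation of both carbinols or of the wrong one. Fallback, setting out from 18 (isolated instead of oxidised): Corey–Bakshi–Shibata reduction of the ketone under catalyst control gives boryl alcohol F5, acetylation gives boryl acetate F6, and oxidation of the carbon–boron bond with NaBO3·4H2O reveals the second hydroxyl only then, which returns to the route at 22.

Step 14. Acylation of the neopentyl-type carbinol may be slow, with isomerisation of the angelate to the tiglate or migration of the acetyl group. Fallback, setting out from 22: carbodiimide/DMAP esterification with 2-[bis(2,2,2-trifluoroethoxy)phosphoryl]propanoic acid (a saturated acid that can be forced without risk to alkene geometry) gives phosphonate ester F7. Still–Gennari olefination (KN(SiMe3)2, 18-crown-6, acetaldehyde, THF, −78 °C) then builds the Z-alkene on the ester and returns to the route at 24.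

Further compounds
F1 | step 9 | aldehyde acid | CC(C=O)[C@@H]1CCC(C)=C[C@@H]1C(C)(C)C(=O)O
F2 | step 9 | propargylic alcohol acid | CC(C(O)C#C)[C@@H]1CCC(C)=C[C@@H]1C(C)(C)C(=O)O
F3 | step 9 | ynone acid | CC(C(=O)C#C)[C@@H]1CCC(C)=C[C@@H]1C(C)(C)C(=O)O
F4 | step 9 | bicyclic dienone | C1=CC(=O)C(C)[C@@H]2CCC(C)=C[C@@H]2C1(C)C
F5 | step 13 | boryl alcohol | CC1(C)OB(OC1(C)C)[C@@H]1C[C@@H](O)[C@@]2(C)[C@@H]3CC=C(C)[C@H]2[C@@H]3C1(C)C
F6 | step 13 | boryl acetate | CC1(C)OB(OC1(C)C)[C@@H]1C[C@@H](OC(C)=O)[C@@]2(C)[C@@H]3CC=C(C)[C@H]2[C@@H]3C1(C)C
F7 | step 14 | phosphonate ester | CC(C(=O)O[C@@H]1C[C@@H](OC(C)=O)[C@@]2(C)[C@@H]3CC=C(C)[C@H]2[C@@H]3C1(C)C)P(=O)(OCC(F)(F)F)OCC(F)(F)F
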